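The readings were generated by integration for substances that don't exist; noise was put on by code.

Single product stalls in spring. Spring is the flask asked about, followed so far; dusk is an earlier run.

| flask | substrate | reagent | temperature | remark | time |
|---|---|---|---|---|---|
| spring | 0.40 M | 0.38 M | 20 °C | the very flask that is asked about, followed so far |  |
| dusk | 0.80 M | 0.38 M | 26 °C | run made earlier |  |
| flask | 0.40 M | 0.380 M | 20 °C |  | 8.0 h |

- spring (time / h: single product / %, substrate / %): 0.417: 14, 82; 0.667: 17, 80; 1.00: 19, 70; 2.00: 21, 59; 3.00: 24, 47; 5.00: 23, 43
- dusk (time / h: single product / %, substrate / %): 0.667: 18, 71; 1.00: 22, 67; 2.00: 22, 60; 3.00: 23, 59; 5.00: 26, 54; 8.00: 25, 47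

(scatter of a reading: 1.5 percentage points)

- elm: at 8.0 h add reagent, 50.0 % of the amount charged, then wait 4.0 h
- birch: at 8.0 h raise the temperature by 15 K, then wait 4.0 h
- oak: change nothing and wait 4.0 h more
- cedar: at 8.0 h take out 90 % of the single product then present, then wait 4.0 h

- single product taken out counts as made
- additions bring no volume worth counting

- single product, in percent of the substrate first charged, at 8.0 h
- the option that brings most further single product ("none" if no option brings more than 2 percentage points) (elm / birch / oak / cedar / none)
- single product present, with what was taken out counted in, in percent of the substrate first charged, after birch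
- single product present, with what was taken out counted in, in percent of the substrate first charged, after cedar

With the main step alone, substrate + reagent → single product, the reagent charge of 95.0 % of the substrate would allow that much single product. Yet spring reads 23 % at 5.00 h, and 34.0 % of the substrate is unaccounted for.

A second step is therefore supposed in the reckoning made here: single product + reagent → double product. Let a and m be substrate and single product as fractions of the charge, with rate constants k and k′. Both rates carry the reagent, so dividing them removes reagent and time:

dm/da = κ m/a − 1, so m = (a − a^κ)/(κ − 1)

Single product stops climbing where a/m = κ. This stall ratio κ = k′/k, the selectivity factor, is read from the two last spring readings as 1.91, with their scatter of 1.5 percentage points in each. The ceiling falls from 95.0 % to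

m_peak = κ^(−κ/(κ − 1)) = 25.7 %

A third process shows in dusk. Its reagent charge, 47.5 % of the substrate, pays for at most 11.2 % of double product at 8.00 h, while 28.0 % is unaccounted for. As an estimate from these scattered readings, about 16.8 % left without reagent, and a must count that substrate as unreacted.

The reckoning here gives about 25.7 % at 8.0 h, above the spring readings. Since a/m in the last spring readings stands at κ, it expects fresh reagent to lose single product.

The forecast gives 24 %, elm, 25 % after birch and 25 % after cedar, holding that “Fresh reagent should restart formation”.

The flask gives 24.1 %, best birch, 36.3 % after birch and 29.3 % after cedar.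

    substrate + reagent → single product (k = 3.20 × 10⁻⁴ L mol⁻¹ s⁻¹, Ea = 80.0 kJ mol⁻¹)
    reagent + single product ⇌ double product (K = 100 L mol⁻¹, k = 7.60 × 10⁻⁴ L mol⁻¹ s⁻¹, Ea = 73.0 kJ mol⁻¹, ΔH = −19.0 kJ mol⁻¹)
    substrate ⇌ dormant form (K = 0.420, k = 5.50 × 10⁻⁶ s⁻¹, Ea = 104 kJ mol⁻¹, ΔH = 28.0 kJ mol⁻¹)
    (constants at 20 °C)

At 8.00 h the flask holds 36.1 % substrate, 6.40 % dormant form and 24.1 % single product, so a/m = 1.76, below κ, and elm changes single product by −6 points while birch adds 12 points. A neighbouring flask is the same flask with 0.095 M of reagent. At 8.00 h this neighbour holds 70.4 % substrate and 10.3 % dormant form, which the reckoning counts as unreacted, so a = 80.8 %. The closed form with the spring κ then gives 15.7 %, and the neighbour holds 15.3 % single product.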